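**Retrosynthetic overview**
- The target is reached last by acid cleavage of the methoxymethyl (MOM) ether on the 3'-hydroxyl of a 7-hydroxyflavanone.
- Key disconnection: ring A (C4a, C5, C6, C7, C8, C8a) is built de novo. Its C4a=C8a edge is the enone C5=C6 bond of a (2S)-2-aryl-2,3-dihydropyran-4-one, and C5, C6, C7 (with its oxygen) and C8 come from 1-methoxy-3-(trimethylsilyloxy)butadiene. A p-tolylsulfinyl group on the enone α-carbon activates the dienophile and leaves as sulfenic acid to aromatise.
- The sulfinyl enone comes from the dihydropyranone by C5 sulfenylation, Stille prenylation of the aryl bromide and oxidation at sulfur. Sulfenylation precedes prenylation because sulfenyl chlorides add to trisubstituted alkenes.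
- Ring C and the C2 stereocentre come from a catalytic asymmetric hetero-Diels–Alder reaction of 3-bromo-4-methoxy-5-(methoxymethoxy)benzaldehyde with the same diene.
- Ring order: ring B is purchased, ring C is formed in step 3, ring A in step 7.

Key step: step 7

Assumption: the (S)-BINOL/Ti(OiPr)4 catalyst is taken to give the 2S dihydropyranone, by analogy with the facial sense of this catalyst family in aldehyde additions. If the first run shows the opposite sense, (R)-BINOL is used and nothing else changes.

Remark: sulfoxide 13 is carried as a mixture of epimers at sulfur, because sulfur is lost in step 7.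

Step 1
Reactants: 1 3-bromo-4,5-dihydroxybenzaldehyde
Product: 2 3-bromo-5-hydroxy-4-methoxybenzaldehyde
Conditions: MeI (1.1 equiv), Li2CO3 (1.5 equiv), DMF, 40 °C
Reagents that add atoms: iodomethane, CI
Why: The C4 hydroxyl, para to the formyl group and ortho to bromine, is the more acidic phenol, so the weak base forms only that phenoxide and the Williamson methylation should occur there (regioselective monoalkylation of a catechol aldehyde).

Step 2
Reactants: 2 3-bromo-5-hydroxy-4-methoxybenzaldehyde
Product: 3 3-bromo-4-methoxy-5-(methoxymethoxy)benzaldehyde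
Conditions: MOMCl, iPr2NEt, CH2Cl2, 0 °C to rt
Reagents that add atoms: chloromethyl methyl ether, COCCl
Why: Standard MOM ether formation on the remaining phenol; the acetal should survive the Lewis-acidic, organometallic and oxidative steps and is removable at the end with dilute acid.

Step 3
Reactants: 3 3-bromo-4-methoxy-5-(methoxymethoxy)benzaldehyde; 4 (E)-1-methoxy-3-(trimethylsilyloxy)buta-1,3-diene
Product: 6 (2S)-2-[3-bromo-4-methoxy-5-(methoxymethoxy)phenyl]-2,3-dihydro-4H-pyran-4-one, via silylated Mukaiyama aldol adduct 5 (not isolated)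
Conditions: (S)-BINOL (20 mol %), Ti(OiPr)4 (10 mol %), 4 Å MS, Et2O, −20 °C; then CF3CO2H (cat.), CH2Cl2, 0 °C; aq. NaHCO3
Reagents that add atoms: none
Why: Catalytic enantioselective hetero-Diels–Alder reaction of an aryl aldehyde with the Danishefsky diene (Mukaiyama aldol pathway, then acid-promoted cyclisation with loss of methanol), in which the chiral titanium BINOLate shields one face of the bound aldehyde and so sets C2 as S.

Step 4
Reactants: 6 (2S)-2-[3-bromo-4-methoxy-5-(methoxymethoxy)phenyl]-2,3-dihydro-4H-pyran-4-one; 7 4-methylbenzenethiol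
Product: 10 (2S)-2-[3-bromo-4-methoxy-5-(methoxymethoxy)phenyl]-5-[(4-methylphenyl)sulfanyl]-2,3-dihydro-4H-pyran-4-one, via 4-methylbenzenesulfenyl chloride 8 (not isolated), via 6-chloro-5-arylsulfanyl adduct 9 (not isolated)
Conditions: 7, N-chlorosuccinimide, CH2Cl2, 0 °C; add to 6, CH2Cl2, −78 to −20 °C; then Et3N, −20 °C to rt
Reagents that add atoms: none
Why: Electrophilic sulfenylation of the enol ether double bond (sulfur adds to the nucleophilic α-carbon C5, chloride to C6, then dehydrochlorination restores the vinylogous ester); it is run while the arene still carries bromine because the sulfenyl chloride would also add to a prenyl double bond.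

Step 5
Reactants: 10 (2S)-2-[3-bromo-4-methoxy-5-(methoxymethoxy)phenyl]-5-[(4-methylphenyl)sulfanyl]-2,3-dihydro-4H-pyran-4-one; 11 tributyl(3-methylbut-2-enyl)stannane
Product: 12 (2S)-2-[4-methoxy-3-(methoxymethoxy)-5-(3-methylbut-2-enyl)phenyl]-5-[(4-methylphenyl)sulfanyl]-2,3-dihydro-4H-pyran-4-one
Conditions: 11 (1.5 equiv), Pd(PPh3)4 (10 mol %), DMF, 100 °C
Reagents that add atoms: none
Why: Stille coupling of the aryl bromide with the allylic stannane, which under phosphine–palladium catalysis in DMF should transfer the prenyl group mainly through its α-carbon; the neutral conditions leave the vinylogous ester, the sulfide and C2 untouched.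

Step 6
Reactants: 12 (2S)-2-[4-methoxy-3-(methoxymethoxy)-5-(3-methylbut-2-enyl)phenyl]-5-[(4-methylphenyl)sulfanyl]-2,3-dihydro-4H-pyran-4-one
Product: 13 (2S)-2-[4-methoxy-3-(methoxymethoxy)-5-(3-methylbut-2-enyl)phenyl]-5-[(4-methylphenyl)sulfinyl]-2,3-dihydro-4H-pyran-4-one (both sulfur epimers)
Conditions: NaIO4 (1.3 equiv), MeOH/THF/H2O, 0 °C to rt
Reagents that add atoms: sodium periodate, [Na+].[O-]I(=O)(=O)=O
Why: Periodate oxidation of a sulfide stops at the sulfoxide and does not epoxidise the prenyl double bond; the sulfur epimers need no separation.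

Step 7
Reactants: 13 (2S)-2-[4-methoxy-3-(methoxymethoxy)-5-(3-methylbut-2-enyl)phenyl]-5-[(4-methylphenyl)sulfinyl]-2,3-dihydro-4H-pyran-4-one; 4 (E)-1-methoxy-3-(trimethylsilyloxy)buta-1,3-diene
Product: 17 (2S)-7-hydroxy-2-[4-methoxy-3-(methoxymethoxy)-5-(3-methylbut-2-enyl)phenyl]chroman-4-one, via silyl enol ether cycloadduct 14 (not isolated), via sulfinyl enone 15 (not isolated), via dienone tautomer 16 (not isolated)
Conditions: 4 (3 equiv), ZnCl2 (1.2 equiv, 1 M in Et2O), CH2Cl2, −30 to 0 °C; CF3CO2H (cat.), CH2Cl2, 0 °C, then aq. NaHCO3; toluene, 70 °C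
Reagents that add atoms: none
Why: Proposed new method: ZnCl2 chelated between the sulfinyl and C4 carbonyl oxygens should make C6 of 13 (future C8a) strongly electrophilic, so the CH2 terminus of 4 bonds there and the methoxy-bearing terminus bonds to C5 of 13 (future C4a), either in an asynchronous [4+2] or by Mukaiyama–Michael addition followed by six-membered closure of the zinc enolate onto the methoxy oxocarbenium, closing carbocyclic ring A as cyclohexene 14 with the silyloxy carbon at C7. Catalytic acid then ionises the allylic methoxy group of the silyl enol ether and gives enone 15, in which the only sp3 hydrogen β to sulfur is C8a–H, cis to the sulfinyl group because both sat on the same side of the dienophile double bond. Warming should then cause syn-elimination of 4-methylbenzenesulfenic acid to dienone 16, which enolises to phenol 17. The closest known reactions are the cycloaddition–sulfoxide elimination aromatisations of 2-sulfinyl quinones and the benzannulation of 3-acceptor-substituted chromones with oxygenated dienes to xanthones; a 2,3-dihydropyran-4-one has not been used in this way. No new stereocentre survives (C4a, C5 and C8a all become sp2), and C2 is safe because no event in the sequence breaks the C2–O1 bond. The step needs two selectivities: regiochemistry placing oxygen on C7, secured by the polarised diene and the electrophilic C8a, and elimination towards C8a, secured by removing the C5–H option through methanol loss before heating.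

Step 8
Reactants: 17 (2S)-7-hydroxy-2-[4-methoxy-3-(methoxymethoxy)-5-(3-methylbut-2-enyl)phenyl]chroman-4-one
Product: 18 erylatissin C, (2S)-7-hydroxy-2-[3-hydroxy-4-methoxy-5-(3-methylbut-2-enyl)phenyl]chroman-4-one
Conditions: 2 M HCl, MeOH/THF, 45 °C
Reagents that add atoms: none
Why: Acid-catalysed transacetalisation of the MOM ether to methanol; the prenyl group has no ortho hydroxyl to cyclise onto and the flavanone C2–O bond should hold in dilute acid at this temperature, so the 2S configuration is kept.

**Compound list**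
1 | 3-bromo-4,5-dihydroxybenzaldehyde | O=Cc1cc(O)c(O)c(Br)c1 | starting material
2 | 3-bromo-5-hydroxy-4-methoxybenzaldehyde | O=Cc1cc(O)c(OC)c(Br)c1 | intermediate
3 | 3-bromo-4-methoxy-5-(methoxymethoxy)benzaldehyde | O=Cc1cc(OCOC)c(OC)c(Br)c1 | intermediate
4 | (E)-1-methoxy-3-(trimethylsilyloxy)buta-1,3-diene | CO/C=C/C(=C)O[Si](C)(C)C | starting material
5 | (1E,5S)-5-[3-bromo-4-methoxy-5-(methoxymethoxy)phenyl]-1-methoxy-5-(trimethylsilyloxy)pent-1-en-3-one | CO/C=C/C(=O)C[C@H](O[Si](C)(C)C)c1cc(OCOC)c(OC)c(Br)c1 | intermediate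
6 | (2S)-2-[3-bromo-4-methoxy-5-(methoxymethoxy)phenyl]-2,3-dihydro-4H-pyran-4-one | O=C1C=CO[C@@H](C1)c1cc(OCOC)c(OC)c(Br)c1 | intermediate
7 | 4-methylbenzenethiol | Cc1ccc(S)cc1 | starting material
8 | 4-methylbenzenesulfenyl chloride | Cc1ccc(SCl)cc1 | intermediate
9 | (2S)-2-[3-bromo-4-methoxy-5-(methoxymethoxy)phenyl]-6-chloro-5-[(4-methylphenyl)sulfanyl]tetrahydro-4H-pyran-4-one (C5/C6 diastereomers) | Cc1ccc(cc1)SC1C(Cl)O[C@@H](CC1=O)c1cc(OCOC)c(OC)c(Br)c1 | intermediate
10 | (2S)-2-[3-bromo-4-methoxy-5-(methoxymethoxy)phenyl]-5-[(4-methylphenyl)sulfanyl]-2,3-dihydro-4H-pyran-4-one | Cc1ccc(cc1)SC1=CO[C@@H](CC1=O)c1cc(OCOC)c(OC)c(Br)c1 | intermediate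
11 | tributyl(3-methylbut-2-enyl)stannane | CCCC[Sn](CCCC)(CCCC)CC=C(C)C | starting material
12 | (2S)-2-[4-methoxy-3-(methoxymethoxy)-5-(3-methylbut-2-enyl)phenyl]-5-[(4-methylphenyl)sulfanyl]-2,3-dihydro-4H-pyran-4-one | Cc1ccc(cc1)SC1=CO[C@@H](CC1=O)c1cc(OCOC)c(OC)c(CC=C(C)C)c1 | intermediate
13 | (2S)-2-[4-methoxy-3-(methoxymethoxy)-5-(3-methylbut-2-enyl)phenyl]-5-[(4-methylphenyl)sulfinyl]-2,3-dihydro-4H-pyran-4-one (both sulfur epimers) | Cc1ccc(cc1)S(=O)C1=CO[C@@H](CC1=O)c1cc(OCOC)c(OC)c(CC=C(C)C)c1 | intermediate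
14 | (2S)-5-methoxy-2-[4-methoxy-3-(methoxymethoxy)-5-(3-methylbut-2-enyl)phenyl]-4a-[(4-methylphenyl)sulfinyl]-7-(trimethylsilyloxy)-2,3,4a,5,8,8a-hexahydro-4H-chromen-4-one (diastereomers at C4a, C5, C8a and S) | Cc1ccc(cc1)S(=O)C12C(OC)C=C(O[Si](C)(C)C)CC1O[C@@H](CC2=O)c1cc(OCOC)c(OC)c(CC=C(C)C)c1 | intermediate
15 | (2S)-2-[4-methoxy-3-(methoxymethoxy)-5-(3-methylbut-2-enyl)phenyl]-4a-[(4-methylphenyl)sulfinyl]-2,3,4a,8a-tetrahydro-4H-chromene-4,7(8H)-dione | Cc1ccc(cc1)S(=O)C12C=CC(=O)CC1O[C@@H](CC2=O)c1cc(OCOC)c(OC)c(CC=C(C)C)c1 | intermediate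
16 | (2S)-2-[4-methoxy-3-(methoxymethoxy)-5-(3-methylbut-2-enyl)phenyl]-2,3-dihydro-4H-chromene-4,7(8H)-dione | O=C1CC2=C(C=C1)C(=O)C[C@H](O2)c1cc(OCOC)c(OC)c(CC=C(C)C)c1 | intermediate
17 | (2S)-7-hydroxy-2-[4-methoxy-3-(methoxymethoxy)-5-(3-methylbut-2-enyl)phenyl]chroman-4-one | COc1c(OCOC)cc([C@@H]2CC(=O)c3ccc(O)cc3O2)cc1CC=C(C)C | intermediate
18 | erylatissin C, (2S)-7-hydroxy-2-[3-hydroxy-4-methoxy-5-(3-methylbut-2-enyl)phenyl]chroman-4-one | COc1c(O)cc([C@@H]2CC(=O)c3ccc(O)cc3O2)cc1CC=C(C)C | target

**Totals**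
Total step count: 8. Longest linear sequence: 8 steps (1 to 18).

**Steps most likely to fail**

Step 7. The push–pull enone may fail to engage the diene before the Lewis acid consumes it. A Michael-type adduct may open the pyranone ring by expelling O1 instead of closing ring A. Sulfoxide elimination may also begin before methanol is lost and take the C5 hydrogen. The fallback uses known flavanone chemistry, sets out from 3 and returns at 18. Stille coupling of 3 with 11 (Pd(PPh3)4, DMF, 100 °C) should give 4-methoxy-3-(methoxymethoxy)-5-(3-methylbut-2-enyl)benzaldehyde F1. Claisen–Schmidt condensation (KOH, EtOH, rt) with 1-[2-hydroxy-4-(methoxymethoxy)phenyl]ethanone F2 (from 2,4-dihydroxyacetophenone, MOMCl and K2CO3 in acetone) should give (E)-1-[2-hydroxy-4-(methoxymethoxy)phenyl]-3-[4-methoxy-3-(methoxymethoxy)-5-(3-methylbut-2-enyl)phenyl]prop-2-en-1-one F3. Intramolecular oxa-Michael cyclisation under a quinidine- or quinine-derived thiourea catalyst of the handedness required for the 2S flavanone is expected to be only moderately selective for an unactivated chalcone, so preparative HPLC on a chiral phase would remove the minor enantiomer and give (2S)-7-(methoxymethoxy)-2-[4-methoxy-3-(methoxymethoxy)-5-(3-methylbut-2-enyl)phenyl]chroman-4-one F4. The conditions of step 8 then remove both MOM groups and give 18.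

Step 5. The prenyl group may transfer through its γ-carbon to give the 1,1-dimethylallyl isomer, and oxidative addition at the electron-rich, ortho-methoxylated bromide may be slow. The fallback sets out from 10 and returns at 12. Stille coupling with allyltributylstannane (Pd(PPh3)4, toluene, 100 °C), which has no regiochemical ambiguity, should give (2S)-2-[4-methoxy-3-(methoxymethoxy)-5-(prop-2-enyl)phenyl]-5-[(4-methylphenyl)sulfanyl]-2,3-dihydro-4H-pyran-4-one F5. Olefin cross-metathesis with excess 2-methylbut-2-ene (second-generation Grubbs catalyst, CH2Cl2, 40 °C) then converts the allyl group into the prenyl group of 12.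

Step 6. Oxidation at the conjugated, weakly nucleophilic sulfur may be slow with periodate, and stronger oxidants risk over-oxidation to the sulfone or epoxidation of the prenyl double bond. The fallback changes the order of events, sets out from 10 and returns at 13. With no alkene yet present, 3-chloroperbenzoic acid (1.0 equiv, CH2Cl2, −78 °C) should give (2S)-2-[3-bromo-4-methoxy-5-(methoxymethoxy)phenyl]-5-[(4-methylphenyl)sulfinyl]-2,3-dihydro-4H-pyran-4-one F6. Stille coupling of F6 with 11 (Pd(PPh3)4, DMF, 100 °C) then gives 13.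

**Further compounds**
F1 | step 7 | 4-methoxy-3-(methoxymethoxy)-5-(3-methylbut-2-enyl)benzaldehyde | O=Cc1cc(OCOC)c(OC)c(CC=C(C)C)c1
F2 | step 7 | 1-[2-hydroxy-4-(methoxymethoxy)phenyl]ethanone | CC(=O)c1ccc(OCOC)cc1O
F3 | step 7 | (E)-1-[2-hydroxy-4-(methoxymethoxy)phenyl]-3-[4-methoxy-3-(methoxymethoxy)-5-(3-methylbut-2-enyl)phenyl]prop-2-en-1-one | COCOc1ccc(C(=O)/C=C/c2cc(OCOC)c(OC)c(CC=C(C)C)c2)c(O)c1
F4 | step 7 | (2S)-7-(methoxymethoxy)-2-[4-methoxy-3-(methoxymethoxy)-5-(3-methylbut-2-enyl)phenyl]chroman-4-one | COCOc1ccc2C(=O)C[C@H](Oc2c1)c1cc(OCOC)c(OC)c(CC=C(C)C)c1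
F5 | step 5 | (2S)-2-[4-methoxy-3-(methoxymethoxy)-5-(prop-2-enyl)phenyl]-5-[(4-methylphenyl)sulfanyl]-2,3-dihydro-4H-pyran-4-one | Cc1ccc(cc1)SC1=CO[C@@H](CC1=O)c1cc(OCOC)c(OC)c(CC=C)c1
F6 | step 6 | (2S)-2-[3-bromo-4-methoxy-5-(methoxymethoxy)phenyl]-5-[(4-methylphenyl)sulfinyl]-2,3-dihydro-4H-pyran-4-one | Cc1ccc(cc1)S(=O)C1=CO[C@@H](CC1=O)c1cc(OCOC)c(OC)c(Br)c1
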